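The route rests on cutting the C1–C15 bond, the link between the stereogenic ring carbon C1 of the 14-membered carbocycle and the exocyclic alkene carbon. Both carbons enter as nucleophiles: C1 as a secondary pinacol boronate next to the C14 oxygen, C15 as a Shapiro-derived alkenyllithium. A Zweifel olefination joins them in one operation; it exploits the C15=CH2 unit sitting on the secondary stereocentre C1 beside C14–OMe, builds that alkene and carries the C1 configuration over with retention. The precursor is an acyclic syn-β-silyloxy boronate, assembled from an (S)-epoxide and a (Z)-allylboronate. The ring is closed afterwards at C5–C6 by sulfone alkylation.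

Key step: step 11

Remark on atom labels: C1 is the ring CH bearing the side chain, C2–C13 run round the ring through the 3Z, 7Z and 11E alkenes (methyls on C4, C8, C12), C14 is CH(OMe) and C15 is the exocyclic alkene carbon; with these labels the target is (1R,14S).

Step 1
Reactants: 1 nerol
Product: 2 tert-butyl{[(2Z)-3,7-dimethylocta-2,6-dien-1-yl]oxy}dimethylsilane
Conditions: TBSCl, imidazole, CH2Cl2, 0 °C→rt
Reagents that add atoms: tert-butyldimethylsilyl chloride, CC(C)(C)[Si](C)(C)Cl
Why: Silyl ether formation masks the future C6 oxygen so that the 7Z alkene of nerol is carried unchanged.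

Step 2
Reactants: 2 neryl TBS ether
Product: 3 (2E,6Z)-8-[(tert-butyldimethylsilyl)oxy]-2,6-dimethylocta-2,6-dien-1-ol
Conditions: SeO2 (cat.), t-BuOOH, salicylic acid (cat.), CH2Cl2, rt
Reagents that add atoms: tert-butyl hydroperoxide (terminal oxygen source, delivered through catalytic SeO2), CC(C)(C)OO
Why: Riley-type allylic oxidation (ene reaction, then [2,3]-sigmatropic shift) should oxidise the (E)-methyl of the terminal prenyl unit, which fixes the 11E alkene and functionalises C13.

Step 3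
Reactants: 3 allylic alcohol
Product: 4 {[(2Z,6E)-8-bromo-3,7-dimethylocta-2,6-dien-1-yl]oxy}(tert-butyl)dimethylsilane
Conditions: CBr4, PPh3, CH2Cl2, 0 °C
Reagents that add atoms: carbon tetrabromide, BrC(Br)(Br)Br
Why: Appel bromination of a primary allylic alcohol proceeds by SN2 without allylic transposition.

Step 4
Reactants: 4 allylic bromide
Product: 6 (4E,8Z)-10-[(tert-butyldimethylsilyl)oxy]-4,8-dimethyldeca-4,8-dienal, via N-cyclohexyl imine 5 (not isolated)
Conditions: CH3CH=NCy (from acetaldehyde and cyclohexylamine), LDA, THF, −78 °C; then 4, −78→0 °C; aq. tartaric acid, rt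
Reagents that add atoms: N-ethylidenecyclohexanamine, CC=NC1CCCCC1; water, O
Why: Metalated-imine (aza-enolate) alkylation at the primary allylic bromide followed by mild hydrolysis should add C14 and C1 as a γ,δ-unsaturated aldehyde.

Step 5
Reactants: 6 aldehyde
Product: 9 (2S)-2-{(2E,6Z)-8-[(tert-butyldimethylsilyl)oxy]-2,6-dimethylocta-2,6-dien-1-yl}oxirane, via chloro aldehyde 7 (not isolated), via chlorohydrin 8 (not isolated)
Conditions: trans-2,5-diphenylpyrrolidine (cat., the antipode that gives the (R)-chloride), NCS, CH2Cl2, 0 °C→rt; NaBH4, MeOH, 0 °C; KOH, EtOH/H2O, rt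
Reagents that add atoms: none
Why: Enamine-catalysed enantioselective α-chlorination sets C14 as the (R)-chloride under catalyst control, and reduction followed by Williamson closure with inversion at C14 should give the (S)-epoxide.

Step 6
Reactants: 10 propargyl alcohol
Product: 12 (2Z)-3-iodo-2-methylprop-2-en-1-ol, via alkenylmagnesium alkoxide 11 (not isolated)
Conditions: MeMgBr, CuI (cat.), THF, −10 °C→rt; then I2, −10 °C; aq. NH4Cl
Reagents that add atoms: methylmagnesium bromide, C[Mg]Br; iodine, II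
Why: Copper-catalysed, alkoxide-directed anti-carbomagnesiation places magnesium cis to the CH2O group, and iodinolysis with retention gives the (Z)-vinyl iodide that defines the 3Z alkene.

Step 7
Reactants: 12 iodo alcohol
Product: 13 tert-butyl{[(2Z)-3-iodo-2-methylprop-2-en-1-yl]oxy}diphenylsilane
Conditions: TBDPSCl, imidazole, CH2Cl2, rt
Reagents that add atoms: tert-butyldiphenylsilyl chloride, CC(C)(C)[Si](Cl)(c1ccccc1)c1ccccc1
Why: Silylation protects the future C5 oxygen with a group that outlasts TBS and TES and is bulky enough to slow silyl migration in step 8.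

Step 8
Reactants: 13 vinyl iodide
Product: 16 tert-butyl{[(2Z)-2-methyl-4-(4,4,5,5-tetramethyl-1,3,2-dioxaborolan-2-yl)but-2-en-1-yl]oxy}diphenylsilane, via alkenyllithium 14 (not isolated), via chloromethyl boronate complex 15 (not isolated)
Conditions: t-BuLi, Et2O, −78 °C; then ClCH2Bpin, −78 °C→rt
Reagents that add atoms: 2-(chloromethyl)-4,4,5,5-tetramethyl-1,3,2-dioxaborolane, ClCB1OC(C)(C)C(C)(C)O1
Why: Iodine–lithium exchange with retention, then Matteson homologation (the alkenyl group migrates from boron to CH2 and displaces chloride) should give the (Z)-allylboronate with C2 cis to C5.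

Step 9
Reactants: 17 6-methylhept-5-en-2-one
Product: 18 N'-(6-methylhept-5-en-2-ylidene)-2,4,6-triisopropylbenzenesulfonohydrazide
Conditions: 2,4,6-triisopropylbenzenesulfonyl hydrazide, HCl (cat.), MeOH, rt
Reagents that add atoms: 2,4,6-triisopropylbenzenesulfonyl hydrazide, NNS(=O)(=O)c1c(C(C)C)cc(C(C)C)cc1C(C)C
Why: Hydrazone condensation provides the Shapiro precursor of the 2-lithio-1-alkene needed in step 11.

Step 10
Reactants: 9 (S)-epoxide; 16 (Z)-allylboronate
Product: 21 (2Z,5S,6S,8E,12Z)-1-[(tert-butyldiphenylsilyl)oxy]-14-[(tert-butyldimethylsilyl)oxy]-2,8,12-trimethyl-5-(4,4,5,5-tetramethyl-1,3,2-dioxaborolan-2-yl)-6-[(triethylsilyl)oxy]tetradeca-2,8,12-triene, via lithiated epoxide 19 (not isolated), via epoxy boronate complex 20 (not isolated)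
Conditions: LiTMP added slowly to 9 + 16, THF, −30 °C; then TESOTf, −78 °C→rt
Reagents that add atoms: triethylsilyl trifluoromethanesulfonate, CC[Si](CC)(CC)OS(=O)(=O)C(F)(F)F
Why: Lithiation–borylation of a terminal epoxide (1,2-metallate rearrangement): LiTMP removes the epoxide hydrogen trans to the C14 substituent, boronate 16 traps the carbenoid with retention, and silyl triflate activation triggers anti-periplanar migration of the allyl group with inversion at C1, so the C1–C2 bond and the (S)-C1–B centre form syn to the C14 oxygen under control of C14.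

Step 11
Reactants: 21 secondary boronate; 18 trisylhydrazone
Product: 25 (2Z,5R,6S,8E,12Z)-1-[(tert-butyldiphenylsilyl)oxy]-14-[(tert-butyldimethylsilyl)oxy]-2,8,12-trimethyl-5-(6-methylhepta-1,5-dien-2-yl)-6-[(triethylsilyl)oxy]tetradeca-2,8,12-triene, via alkenyllithium 22 (not isolated), via alkenyl boronate complex 23 (not isolated), via iodo boronate 24 (not isolated)
Conditions: 18, n-BuLi, THF, −78→0 °C; then 21, −78 °C; I2, THF; NaOMe, MeOH, −78 °C→rt
Reagents that add atoms: none
Why: The Shapiro-derived 2-lithio-1,5-diene 22 adds to boron of 21 to give the tetracoordinate complex 23; iodine activates the alkenyl group as an iodonium ion, the C1–B bond migrates to C15 anti to iodine, and methoxide triggers anti elimination of boron and iodide from 24 to reveal C15=CH2. This is a Zweifel olefination of a secondary pinacol boronate with an α-substituted vinyllithium, a precedented reaction type that couples two carbon nucleophiles through an oxidative trigger. No ring is closed. No new stereocentre forms: the migrating carbon C1 keeps its configuration (retention, set relative to C14 in step 10), and the course of the elimination is irrelevant because the new alkene is 1,1-disubstituted. The step needs iodine to react with the boronate complex rather than with the four other alkenes, and the β-silyloxy group to survive; the much higher nucleophilicity of the ate complex at −78 °C and the poor leaving-group ability of the silyloxide should secure both.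

Step 12
Reactants: 25 tris-silyl ether
Product: 26 (2Z,6E,9S,10R,12Z)-14-[(tert-butyldiphenylsilyl)oxy]-3,7,13-trimethyl-10-(6-methylhepta-1,5-dien-2-yl)tetradeca-2,6,12-triene-1,9-diol
Conditions: CSA (cat.), MeOH/CH2Cl2, 0 °C
Reagents that add atoms: none
Why: Acid-catalysed methanolysis cleaves the secondary TES and primary TBS ethers while the more robust TBDPS ether at C5 should remain.

Step 13
Reactants: 26 diol
Product: 28 (2Z,5R,6S,8E,12Z)-1-[(tert-butyldiphenylsilyl)oxy]-2,8,12-trimethyl-5-(6-methylhepta-1,5-dien-2-yl)-14-(phenylsulfonyl)tetradeca-2,8,12-trien-6-ol, via allylic chloride 27 (not isolated)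
Conditions: NCS, Me2S, CH2Cl2, −25→0 °C; then PhSO2Na, Bu4NI (cat.), DMF, rt
Reagents that add atoms: sodium benzenesulfinate, [Na+].[O-]S(=O)c1ccccc1
Why: Corey–Kim chlorination is selective for the primary allylic alcohol over the secondary C14 hydroxyl, and SN2 S-alkylation of the sulfinate should give the C6 sulfone with the 7Z geometry intact.

Step 14
Reactants: 28 hydroxy sulfone
Product: 29 tert-butyl{[(2Z,5R,6S,8E,12Z)-6-methoxy-2,8,12-trimethyl-5-(6-methylhepta-1,5-dien-2-yl)-14-(phenylsulfonyl)tetradeca-2,8,12-trien-1-yl]oxy}diphenylsilane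
Conditions: MeOTf, 2,6-di-tert-butyl-4-methylpyridine, CH2Cl2, 0 °C→rt
Reagents that add atoms: methyl trifluoromethanesulfonate, COS(=O)(=O)C(F)(F)F
Why: O-Methylation with methyl triflate and a hindered, non-nucleophilic base installs the C14 methyl ether without deprotonating the sulfone.

Step 15
Reactants: 29 silyl ether
Product: 30 (2Z,5R,6S,8E,12Z)-6-methoxy-2,8,12-trimethyl-5-(6-methylhepta-1,5-dien-2-yl)-14-(phenylsulfonyl)tetradeca-2,8,12-trien-1-ol
Conditions: TBAF, AcOH, THF, rt
Reagents that add atoms: none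
Why: Buffered fluoride desilylation frees the C5 allylic alcohol without base-induced isomerisation of the allylic sulfone.

Step 16
Reactants: 30 allylic alcohol
Product: 31 {[(2Z,6E,9S,10R,12Z)-14-chloro-9-methoxy-3,7,13-trimethyl-10-(6-methylhepta-1,5-dien-2-yl)tetradeca-2,6,12-trien-1-yl]sulfonyl}benzene
Conditions: NCS, Me2S, CH2Cl2, −25→0 °C
Reagents that add atoms: N-chlorosuccinimide, ClN1C(=O)CCC1=O
Why: Corey–Kim chlorination converts the primary allylic alcohol into the chloride by SN2 without transposition or loss of the 3Z geometry.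

Step 17
Reactants: 31 chloro sulfone
Product: 32 (1E,5Z,9Z,12R,13S)-13-methoxy-1,5,9-trimethyl-12-(6-methylhepta-1,5-dien-2-yl)-7-(phenylsulfonyl)cyclotetradeca-1,5,9-triene (C7 epimers, ring C6 in target labels)
Conditions: NaHMDS, THF, slow addition of 31 (high dilution), 0 °C→rt
Reagents that add atoms: none
Why: Intramolecular SN2 alkylation of the sulfonyl-stabilised allylic carbanion (α-attack at C6) by the allylic chloride closes the 14-membered ring at C5–C6, a standard ring closure for polyprenoid carbocycles; the new C6 centre is removed in step 18.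

Step 18
Reactants: 32 macrocyclic sulfone
Product: 33 (1E,5Z,9Z,12R,13S)-13-methoxy-1,5,9-trimethyl-12-(6-methylhepta-1,5-dien-2-yl)cyclotetradeca-1,5,9-triene (target)
Conditions: PdCl2(dppp) (cat.), LiBHEt3, THF, 0 °C
Reagents that add atoms: none
Why: Palladium-catalysed reductive desulfonylation via the π-allyl complex should deliver hydride to the less substituted terminus C6, and the 7Z geometry should hold because isomerisation would need a σ-complex at the fully substituted C8.

Compound list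
1 | nerol, (2Z)-3,7-dimethylocta-2,6-dien-1-ol | OC/C=C(/C)CCC=C(C)C | starting material
2 | tert-butyl{[(2Z)-3,7-dimethylocta-2,6-dien-1-yl]oxy}dimethylsilane | CC(C)(C)[Si](C)(C)OC/C=C(/C)CCC=C(C)C | intermediate
3 | (2E,6Z)-8-[(tert-butyldimethylsilyl)oxy]-2,6-dimethylocta-2,6-dien-1-ol | CC(C)(C)[Si](C)(C)OC/C=C(/C)CC/C=C(\C)CO | intermediate
4 | {[(2Z,6E)-8-bromo-3,7-dimethylocta-2,6-dien-1-yl]oxy}(tert-butyl)dimethylsilane | CC(C)(C)[Si](C)(C)OC/C=C(/C)CC/C=C(\C)CBr | intermediate
5 | N-cyclohexyl imine of aldehyde 6 (not isolated) | CC(C)(C)[Si](C)(C)OC/C=C(/C)CC/C=C(\C)CCC=NC1CCCCC1 | intermediate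
6 | (4E,8Z)-10-[(tert-butyldimethylsilyl)oxy]-4,8-dimethyldeca-4,8-dienal | CC(C)(C)[Si](C)(C)OC/C=C(/C)CC/C=C(\C)CCC=O | intermediate
7 | (2R,4E,8Z)-2-chloro-10-[(tert-butyldimethylsilyl)oxy]-4,8-dimethyldeca-4,8-dienal (not isolated) | CC(C)(C)[Si](C)(C)OC/C=C(/C)CC/C=C(\C)C[C@@H](Cl)C=O | intermediate
8 | (2R,4E,8Z)-2-chloro-10-[(tert-butyldimethylsilyl)oxy]-4,8-dimethyldeca-4,8-dien-1-ol (not isolated) | CC(C)(C)[Si](C)(C)OC/C=C(/C)CC/C=C(\C)C[C@@H](Cl)CO | intermediate
9 | (2S)-2-{(2E,6Z)-8-[(tert-butyldimethylsilyl)oxy]-2,6-dimethylocta-2,6-dien-1-yl}oxirane | CC(C)(C)[Si](C)(C)OC/C=C(/C)CC/C=C(\C)C[C@H]1CO1 | intermediate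
10 | propargyl alcohol, prop-2-yn-1-ol | C#CCO | starting material
11 | (Z)-alkenylmagnesium bromide alkoxide from anti-carbomagnesiation (not isolated) | Br[Mg]/C=C(/C)CO[Mg]Br | intermediate
12 | (2Z)-3-iodo-2-methylprop-2-en-1-ol | I/C=C(/C)CO | intermediate
13 | tert-butyl{[(2Z)-3-iodo-2-methylprop-2-en-1-yl]oxy}diphenylsilane | I/C=C(/C)CO[Si](c1ccccc1)(c1ccccc1)C(C)(C)C | intermediate
14 | (Z)-alkenyllithium from 13 (not isolated) | [Li]/C=C(/C)CO[Si](c1ccccc1)(c1ccccc1)C(C)(C)C | intermediate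
15 | lithium (chloromethyl)(alkenyl) pinacol boronate complex (not isolated) | [Li+].ClC[B-]1(/C=C(/C)CO[Si](c2ccccc2)(c2ccccc2)C(C)(C)C)OC(C)(C)C(C)(C)O1 | intermediate
16 | tert-butyl{[(2Z)-2-methyl-4-(4,4,5,5-tetramethyl-1,3,2-dioxaborolan-2-yl)but-2-en-1-yl]oxy}diphenylsilane | CC1(C)OB(C/C=C(/C)CO[Si](c2ccccc2)(c2ccccc2)C(C)(C)C)OC1(C)C | intermediate
17 | 6-methylhept-5-en-2-one | CC(=O)CCC=C(C)C | starting material
18 | N'-(6-methylhept-5-en-2-ylidene)-2,4,6-triisopropylbenzenesulfonohydrazide | CC(CCC=C(C)C)=NNS(=O)(=O)c1c(C(C)C)cc(C(C)C)cc1C(C)C | intermediate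
19 | trans-lithiated epoxide from 9, lithium on C1 (not isolated) | CC(C)(C)[Si](C)(C)OC/C=C(/C)CC/C=C(\C)C[C@@H]1O[C@H]1[Li] | intermediate
20 | lithium epoxy(allyl) pinacol boronate complex (not isolated) | [Li+].CC(C)(C)[Si](C)(C)OC/C=C(/C)CC/C=C(\C)C[C@@H]1O[C@H]1[B-]2(C/C=C(/C)CO[Si](c3ccccc3)(c3ccccc3)C(C)(C)C)OC(C)(C)C(C)(C)O2 | intermediate
21 | (2Z,5S,6S,8E,12Z)-1-[(tert-butyldiphenylsilyl)oxy]-14-[(tert-butyldimethylsilyl)oxy]-2,8,12-trimethyl-5-(4,4,5,5-tetramethyl-1,3,2-dioxaborolan-2-yl)-6-[(triethylsilyl)oxy]tetradeca-2,8,12-triene | CC(C)(C)[Si](C)(C)OC/C=C(/C)CC/C=C(\C)C[C@H](O[Si](CC)(CC)CC)[C@@H](B1OC(C)(C)C(C)(C)O1)C/C=C(/C)CO[Si](c1ccccc1)(c1ccccc1)C(C)(C)C | intermediate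
22 | (6-methylhepta-1,5-dien-2-yl)lithium (not isolated) | [Li]C(=C)CCC=C(C)C | intermediate
23 | lithium alkenyl(sec-alkyl) pinacol boronate complex from 21 and 22 (not isolated) | [Li+].CC(C)(C)[Si](C)(C)OC/C=C(/C)CC/C=C(\C)C[C@H](O[Si](CC)(CC)CC)[C@@H]([B-]1(C(=C)CCC=C(C)C)OC(C)(C)C(C)(C)O1)C/C=C(/C)CO[Si](c1ccccc1)(c1ccccc1)C(C)(C)C | intermediate
24 | β-iodo tertiary boronate after 1,2-migration, C15 epimers (not isolated) | CC(C)(C)[Si](C)(C)OC/C=C(/C)CC/C=C(\C)C[C@H](O[Si](CC)(CC)CC)[C@@H](C(CI)(CCC=C(C)C)B1OC(C)(C)C(C)(C)O1)C/C=C(/C)CO[Si](c1ccccc1)(c1ccccc1)C(C)(C)C | intermediate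
25 | (2Z,5R,6S,8E,12Z)-1-[(tert-butyldiphenylsilyl)oxy]-14-[(tert-butyldimethylsilyl)oxy]-2,8,12-trimethyl-5-(6-methylhepta-1,5-dien-2-yl)-6-[(triethylsilyl)oxy]tetradeca-2,8,12-triene | CC(C)(C)[Si](C)(C)OC/C=C(/C)CC/C=C(\C)C[C@H](O[Si](CC)(CC)CC)[C@@H](C(=C)CCC=C(C)C)C/C=C(/C)CO[Si](c1ccccc1)(c1ccccc1)C(C)(C)C | intermediate
26 | (2Z,6E,9S,10R,12Z)-14-[(tert-butyldiphenylsilyl)oxy]-3,7,13-trimethyl-10-(6-methylhepta-1,5-dien-2-yl)tetradeca-2,6,12-triene-1,9-diol | OC/C=C(/C)CC/C=C(\C)C[C@H](O)[C@@H](C(=C)CCC=C(C)C)C/C=C(/C)CO[Si](c1ccccc1)(c1ccccc1)C(C)(C)C | intermediate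
27 | C6 allylic chloride of 26 (not isolated) | ClC/C=C(/C)CC/C=C(\C)C[C@H](O)[C@@H](C(=C)CCC=C(C)C)C/C=C(/C)CO[Si](c1ccccc1)(c1ccccc1)C(C)(C)C | intermediate
28 | (2Z,5R,6S,8E,12Z)-1-[(tert-butyldiphenylsilyl)oxy]-2,8,12-trimethyl-5-(6-methylhepta-1,5-dien-2-yl)-14-(phenylsulfonyl)tetradeca-2,8,12-trien-6-ol | O=S(=O)(C/C=C(/C)CC/C=C(\C)C[C@H](O)[C@@H](C(=C)CCC=C(C)C)C/C=C(/C)CO[Si](c1ccccc1)(c1ccccc1)C(C)(C)C)c1ccccc1 | intermediate
29 | tert-butyl{[(2Z,5R,6S,8E,12Z)-6-methoxy-2,8,12-trimethyl-5-(6-methylhepta-1,5-dien-2-yl)-14-(phenylsulfonyl)tetradeca-2,8,12-trien-1-yl]oxy}diphenylsilane | O=S(=O)(C/C=C(/C)CC/C=C(\C)C[C@H](OC)[C@@H](C(=C)CCC=C(C)C)C/C=C(/C)CO[Si](c1ccccc1)(c1ccccc1)C(C)(C)C)c1ccccc1 | intermediate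
30 | (2Z,5R,6S,8E,12Z)-6-methoxy-2,8,12-trimethyl-5-(6-methylhepta-1,5-dien-2-yl)-14-(phenylsulfonyl)tetradeca-2,8,12-trien-1-ol | O=S(=O)(C/C=C(/C)CC/C=C(\C)C[C@H](OC)[C@@H](C(=C)CCC=C(C)C)C/C=C(/C)CO)c1ccccc1 | intermediate
31 | {[(2Z,6E,9S,10R,12Z)-14-chloro-9-methoxy-3,7,13-trimethyl-10-(6-methylhepta-1,5-dien-2-yl)tetradeca-2,6,12-trien-1-yl]sulfonyl}benzene | O=S(=O)(C/C=C(/C)CC/C=C(\C)C[C@H](OC)[C@@H](C(=C)CCC=C(C)C)C/C=C(/C)CCl)c1ccccc1 | intermediate
32 | (1E,5Z,9Z,12R,13S)-13-methoxy-1,5,9-trimethyl-12-(6-methylhepta-1,5-dien-2-yl)-7-(phenylsulfonyl)cyclotetradeca-1,5,9-triene, C7 epimers | C=C(CCC=C(C)C)[C@H]1C/C=C(/C)CC(S(=O)(=O)c2ccccc2)/C=C(/C)CC/C=C(\C)C[C@@H]1OC | intermediate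
33 | (1E,5Z,9Z,12R,13S)-13-methoxy-1,5,9-trimethyl-12-(6-methylhepta-1,5-dien-2-yl)cyclotetradeca-1,5,9-triene | C=C(CCC=C(C)C)[C@H]1C/C=C(/C)CC/C=C(/C)CC/C=C(\C)C[C@@H]1OC | target

Total step count: 18.
Longest linear sequence: 14 steps (steps 1–5 and 10–18, from nerol).

Steps most likely to fail

Step 10. LiTMP may deprotonate the allylboronate α to boron, or the lithiated epoxide may decompose by carbenoid pathways before boron captures it, so that the C1–B centre never forms. The fallback replaces the 1,2-metallate shift by alkene diboration and cross-coupling. It sets out from epoxide 9 and uses vinyl iodide 13. Opening of 9 with excess dimethylsulfonium methylide (Me3S+ I−, n-BuLi, THF) would give (3S,5E,9Z)-11-[(tert-butyldimethylsilyl)oxy]-5,9-dimethylundeca-1,5,9-trien-3-ol F1. Silylation (TESCl, imidazole) would give its triethylsilyl ether F2. Platinum-catalysed enantioselective diboration of the terminal alkene (Pt(dba)3, TADDOL-derived phosphonite chosen for the (S)-C1 centre, B2pin2) would give the 1,2-bis(boronate) F3. Suzuki–Miyaura coupling selective for the primary C–B bond of F3 with 13 (Pd(OAc)2, RuPhos, KOH, THF/H2O) would come back to the route at 21.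

Step 17. Intermolecular alkylation may outrun ring closure, and the strong base may consume the allylic chloride by elimination or SN2′ attack. The fallback sets out from alcohol 30 and comes back at 32, skipping chloride 31. It is a neutral Mitsunobu-type redox condensation with cyanomethylenetrimethylphosphorane (toluene, 100 °C, slow addition), a reaction known intermolecularly for C-alkylation of allylic aryl sulfones with primary alcohols but not for ring closure of this size. The carbanion is then generated only transiently next to the activated alcohol, without any strong base; this fallback makes no compound outside the list (F0).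

Step 11. The hindered secondary boronate may form the boronate complex incompletely, iodine may attack the other alkenes, or the β-silyloxy group may be lost from the ate complex. The fallback builds the 1,1-disubstituted alkene stepwise and sets out from 21. Matteson homologation (CH2Cl2, n-BuLi, THF, −100 °C→rt; C1 migrates with retention) would give the α-chloro boronate F4. Oxidation (NaBO3, THF/H2O) would give the aldehyde F5, and addition of (4-methylpent-3-enyl)magnesium bromide the secondary alcohol F6. Dess–Martin oxidation would give the ketone F7, and Wittig methylenation (Ph3P=CH2, THF, 0 °C) would come back to the route at 25.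

Further compounds
F1 | step 10 | (3S,5E,9Z)-11-[(tert-butyldimethylsilyl)oxy]-5,9-dimethylundeca-1,5,9-trien-3-ol | CC(C)(C)[Si](C)(C)OC/C=C(/C)CC/C=C(\C)C[C@H](O)C=C
F2 | step 10 | triethylsilyl ether of F1 | CC(C)(C)[Si](C)(C)OC/C=C(/C)CC/C=C(\C)C[C@H](O[Si](CC)(CC)CC)C=C
F3 | step 10 | (2S,3S)-1,2-bis(pinacolboronate) from diboration of F2 | CC(C)(C)[Si](C)(C)OC/C=C(/C)CC/C=C(\C)C[C@H](O[Si](CC)(CC)CC)[C@@H](B1OC(C)(C)C(C)(C)O1)CB1OC(C)(C)C(C)(C)O1
F4 | step 11 | α-chloro boronate from one-carbon homologation of 21 (CHCl epimers) | CC(C)(C)[Si](C)(C)OC/C=C(/C)CC/C=C(\C)C[C@H](O[Si](CC)(CC)CC)[C@@H](C(Cl)B1OC(C)(C)C(C)(C)O1)C/C=C(/C)CO[Si](c1ccccc1)(c1ccccc1)C(C)(C)C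
F5 | step 11 | aldehyde at C15 (C1–CHO) | CC(C)(C)[Si](C)(C)OC/C=C(/C)CC/C=C(\C)C[C@H](O[Si](CC)(CC)CC)[C@@H](C=O)C/C=C(/C)CO[Si](c1ccccc1)(c1ccccc1)C(C)(C)C
F6 | step 11 | secondary alcohol at C15 after Grignard addition (epimers) | CC(C)(C)[Si](C)(C)OC/C=C(/C)CC/C=C(\C)C[C@H](O[Si](CC)(CC)CC)[C@@H](C(O)CCC=C(C)C)C/C=C(/C)CO[Si](c1ccccc1)(c1ccccc1)C(C)(C)C
F7 | step 11 | ketone at C15 | CC(C)(C)[Si](C)(C)OC/C=C(/C)CC/C=C(\C)C[C@H](O[Si](CC)(CC)CC)[C@@H](C(=O)CCC=C(C)C)C/C=C(/C)CO[Si](c1ccccc1)(c1ccccc1)C(C)(C)C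
F0 | step 17 | none | none
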